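The vessel is closed, stirred and held at one temperature. Solid reagent lies in a solution of starting material, none of the solid is dissolved at the start, and target grows.

| setting | south | north-west | north | amber | red |
|---|---|---|---|---|---|
| starting material | 14 mM | 35 mM | 12 mM | 25 mM | 12 mM |
| solid reagent | 15.6 mM | 15.6 mM | 18 mM | 25.0 mM | 15.6 mM |
| temperature | 20 °C | 35 °C | 20 °C | 35 °C | 35 °C |
| remark | run made earlier | run made earlier | run made earlier |  |  |
| time |  |  |  | 2.0 min | 2.0 min |

south run (percent of the starting material charged)

| time / min | target / % | starting material / % |
|---|---|---|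
| 0.667 | 0.5 | 96.4 |
| 1.33 | 3.2 | 92.8 |
| 2.00 | 5.0 | 88.7 |
| 3.00 | 10.2 | 82.9 |
| 4.00 | 13.3 | 78.9 |

north-west run (percent of the starting material charged)

| time / s | target / % | starting material / % |
|---|---|---|
| 20.0 | 4.0 | 88.2 |
| 40.0 | 12.3 | 78.6 |
| 60.0 | 19.4 | 70.4 |
| 80.0 | 27.4 | 63.6 |
| 90.0 | 32.9 | 58.5 |
| 120 | 40.1 | 49.3 |

north run (percent of the starting material charged)

| time / min | target / % | starting material / % |
|---|---|---|
| 0.333 | 0.2 | 97.4 |
| 1.00 | 2.4 | 94.5 |
| 2.00 | 5.3 | 88.7 |
| 3.00 | 9.2 | 83.7 |
| 4.00 | 14.1 | 78.2 |

(standard deviation of a reading: 0.5 percentage points)

- solid, in amounts per volume of the solution: solid reagent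
- the analysis behind the earlier runs scatters by 0.5 percentage points, standard deviation
- at the start none of the solid reagent is in solution
- a reading or a percentage of target counts all its forms, free or not

* the flask that ends with the higher amount of target, in percent of the starting material charged, or "neither" when 2 percentage points or less lies between them (amber / red / neither)
* final target, as a percentage of the starting material charged, in amber
* final target, as a percentage of the starting material charged, in red

Two chemists read these runs differently. The first holds that the solid feeds the target. In the north-west run, target reached 14.0 mM, less than the 15.6 mM of solid charged. Red has 1.30 of solid per starting material and amber 1.00, so the first chemist expects red to finish ahead by more than the margin.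

The second answers that the north-west flask lost 17.7 mM of starting material, more than its solid charge. At 20 °C, south and north had 1.11 and 1.50 of solid per starting material, yet they read 13.3% and 14.1% of target at 4.00 min.

The second chemist therefore carries one number: the half-life of starting material at 35 °C, the time in which a first-order loss takes any charge to half, 1.96 min, read from the north-west run. Since 2.0 min is the time of that run's last reading, my own reckoning puts both flasks at its 40.1% of target, with nothing between them.

The forecast says neither, with 41% in amber and 40% in red, taking the loss as “first order in starting material and almost independent of solid”; it sets amber a little higher than my equal figures do.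

The flask gives neither: 40.7% in amber and 40.6% in red.

    starting material → intermediate A (k = 0.00530 s⁻¹, Ea = 91.0 kJ mol⁻¹)
    coupling partner + intermediate A → side product (k = 1.40 M⁻¹ s⁻¹, Ea = 59.0 kJ mol⁻¹)
    starting material ⇌ intermediate B (K = 0.180, k = 6.90 × 10⁻⁴ s⁻¹, Ea = 82.0 kJ mol⁻¹, ΔH = −76.0 kJ mol⁻¹)
    intermediate A → target (k = 0.0650 s⁻¹, Ea = 69.0 kJ mol⁻¹)
    2 coupling partner → homo dimer (k = 0.310 M⁻¹ s⁻¹, Ea = 66.0 kJ mol⁻¹)
    coupling partner + target ⇌ idle adduct, settled at all times (K = 71.0 M⁻¹, ΔH = −34.0 kJ mol⁻¹)
    solid reagent ⇌ coupling partner, rate k7*(cs7 - [coupling partner]) while solid is left; crystals form when [coupling partner] > cs7 (solubility = 4.20 mM, k = 0.00450 s⁻¹)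
    (constants at 35 °C)

At 2.00 min in red, intermediate A goes on to target 36 times as fast as it goes with coupling partner to side product, a selectivity factor. At that time red holds 0.696% of side product and amber 0.590%. The half-life reckons 49.3% of starting material left at 2.0 min, and red holds 50%. For the same flask read at 5.0 min it reckons 17.1%, and that flask holds 19.1%.

The runs come from a simulation with made-up constants; noise was put on by code.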